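**Retrosynthetic overview**
- Final C=C: the homoprenyl terminus is unmasked last by Wittig isopropylidenation of a lactol, so no chain alkene is present during the key step.
- Key disconnection: the C3a–C3 and O1–C2 bonds of the dihydrofuran are made in one oxidative [3+2]. C6 of a prenylated triketone, normally a nucleophile, is reversed in polarity by one-electron oxidation (α,α′-diketo radical, an enolonium equivalent) and joined to the nucleophilic =CH2 terminus of an (S)-linalool-derived vinyl carbinol.
- Triketone: phloroglucinol → Friedel–Crafts acylation with the (R)-2-methylbutanoyl unit → dearomatising gem-dimethylation → C-prenylation.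
- Ring order: the carbocycle is bought as the arene and dearomatised early; the dihydrofuran ring is formed in the key step. The acyl and carbinol stereocentres come from the chiral pool; C2 and C3a arise in the key step without useful selectivity and the wanted isomer is separated.

Assumption: (R)-2-methylbutanoic acid and (S)-(+)-linalool are bought enantioenriched; products from their minor enantiomers are diastereomers of 10 and are removed in the step-5 separation.

**Step 1**
Reactants: 1 phloroglucinol; 2 (R)-2-methylbutanoic acid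
Product: 4 (2R)-2-methyl-1-(2,4,6-trihydroxyphenyl)butan-1-one, via (R)-2-methylbutanoyl chloride 3 (not isolated)
Conditions: 2, (COCl)2, cat. DMF, CH2Cl2, 0 °C → rt; then 1, AlCl3 (4 equiv), PhNO2/CH2Cl2, 0 °C → rt; aq. HCl work-up
Reagents that add atoms: none
Why: Friedel–Crafts acylation of the electron-rich arene stops after one acylation because the chelated aryl ketone is deactivated, and the α-stereocentre of 2 is carried through unchanged (no base, room temperature).

**Step 2**
Reactants: 4 (2R)-2-methyl-1-(2,4,6-trihydroxyphenyl)butan-1-one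
Product: 5 3,5-dihydroxy-4,4-dimethyl-2-[(2R)-2-methylbutanoyl]cyclohexa-2,5-dien-1-one
Conditions: NaOMe (3 equiv), MeI (2.2 equiv), MeOH, 0 °C → rt
Reagents that add atoms: iodomethane, CI
Why: Dearomatising double C-methylation (SN2 alkylation of the phenolate carbon, the second methyl entering the already methylated carbon) gives the gem-dimethyl vinylogous acid, while the acyl α-centre is shielded because the β-triketone is present as its enolate.

**Step 3**
Reactants: 5 3,5-dihydroxy-4,4-dimethyl-2-[(2R)-2-methylbutanoyl]cyclohexa-2,5-dien-1-one; 6 prenyl bromide (1-bromo-3-methylbut-2-ene)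
Product: 7 3,5-dihydroxy-4,4-dimethyl-6-(3-methylbut-2-en-1-yl)-2-[(2R)-2-methylbutanoyl]cyclohexa-2,5-dien-1-one
Conditions: NaOMe (2 equiv), 6 (1.0 equiv), MeOH, 0 °C
Reagents that add atoms: none
Why: SN2 C-alkylation of the soft dianion at the only remaining ring CH with an allylic bromide in a protic medium favours C- over O-alkylation, and one equivalent of 6 limits double prenylation.

**Step 4**
Reactants: 8 (S)-linalool
Product: 9 (5S)-5-ethenyl-5-methyloxolan-2-ol
Conditions: O3 (1.0 equiv), CH2Cl2/MeOH, −78 °C; then Me2S, −78 °C → rt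
Reagents that add atoms: ozone, [O-][O+]=O
Why: Chemoselective ozonolysis cleaves the electron-rich trisubstituted alkene much faster than the vinyl group, and the hydroxy aldehyde closes to the lactol (anomers) with the carbinol centre untouched; this removes the alkene that would otherwise compete with the vinyl group and act as a 5-exo radical trap in step 5.

**Step 5 (key step)**
Reactants: 7 3,5-dihydroxy-4,4-dimethyl-6-(3-methylbut-2-en-1-yl)-2-[(2R)-2-methylbutanoyl]cyclohexa-2,5-dien-1-one; 9 (5S)-5-ethenyl-5-methyloxolan-2-ol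
Product: 10 (2R,3aS)-2-[(2S)-5-hydroxy-2-methyloxolan-2-yl]-5,5-dimethyl-7-[(2R)-2-methylbutanoyl]-3a-(3-methylbut-2-en-1-yl)-3,3a-dihydro-1-benzofuran-4,6(2H,5H)-dione
Conditions: Mn(OAc)3·2H2O (2.3 equiv), 9 (4 equiv), degassed AcOH, N2, 25–40 °C; chromatography then preparative HPLC
Reagents that add atoms: none
Why: Proposed new method: one-electron oxidation of the manganese enolate of 7 turns the normally nucleophilic C6 into an electrophilic α,α′-diketo radical (an enolonium equivalent) that adds through its prenyl-bearing carbon to the unhindered =CH2 terminus of 9, and the secondary adduct radical is oxidised by a second trivalent manganese within the chelated β-triketone so that the C1 enol oxygen closes the dihydrofuran (the C5 oxygen cannot give an enol ether); the closest known reactions are the Mn(OAc)3 oxidative radical [3+2] dihydrofuran annulation of cyclic 1,3-diones with alkenes and the intramolecular C6-radical cyclisations of dearomatised acylphloroglucinols; C3a and C2 are both created here with little facial bias, so about four diastereomers are expected and the (2R,3aS) isomer (roughly a quarter of the mixture, prenyl cis to the C2 substituent by NOE) is isolated.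

**Step 6**
Reactants: 10 (2R,3aS)-2-[(2S)-5-hydroxy-2-methyloxolan-2-yl]-5,5-dimethyl-7-[(2R)-2-methylbutanoyl]-3a-(3-methylbut-2-en-1-yl)-3,3a-dihydro-1-benzofuran-4,6(2H,5H)-dione
Product: 11 (2R,3aS)-2-[(2S)-2-hydroxy-6-methylhept-5-en-2-yl]-5,5-dimethyl-7-[(2R)-2-methylbutanoyl]-3a-(3-methylbut-2-en-1-yl)-3,3a-dihydro-1-benzofuran-4,6(2H,5H)-dione
Conditions: i-PrPPh3+ I− (3 equiv), KN(SiMe3)2 (2.9 equiv), THF, 0 °C; then 10, −78 → 0 °C
Reagents that add atoms: isopropyltriphenylphosphonium iodide, CC(C)[P+](c1ccccc1)(c1ccccc1)c1ccccc1.[I-]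
Why: Wittig olefination of the open hydroxy-aldehyde form of the lactol by the unstabilised ylide installs the isopropylidene terminus and frees the tertiary alcohol, while low temperature spares the hindered or vinylogous-ester ring carbonyls and the enolisable acyl α-centre; no stereocentre is touched.

**Compound list**
1 | phloroglucinol (benzene-1,3,5-triol) | Oc1cc(O)cc(O)c1 | starting material
2 | (R)-2-methylbutanoic acid | CC[C@@H](C)C(O)=O | starting material
3 | (R)-2-methylbutanoyl chloride (not isolated) | CC[C@@H](C)C(Cl)=O | intermediate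
4 | (2R)-2-methyl-1-(2,4,6-trihydroxyphenyl)butan-1-one | CC[C@@H](C)C(=O)c1c(O)cc(O)cc1O | intermediate
5 | 3,5-dihydroxy-4,4-dimethyl-2-[(2R)-2-methylbutanoyl]cyclohexa-2,5-dien-1-one (enol form of the 2-acyl-4,4-dimethylcyclohexane-1,3,5-trione) | CC[C@@H](C)C(=O)C1=C(O)C(C)(C)C(O)=CC1=O | intermediate
6 | prenyl bromide (1-bromo-3-methylbut-2-ene) | CC(C)=CCBr | starting material
7 | 3,5-dihydroxy-4,4-dimethyl-6-(3-methylbut-2-en-1-yl)-2-[(2R)-2-methylbutanoyl]cyclohexa-2,5-dien-1-one | CC[C@@H](C)C(=O)C1=C(O)C(C)(C)C(O)=C(CC=C(C)C)C1=O | intermediate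
8 | (S)-linalool [(3S)-3,7-dimethylocta-1,6-dien-3-ol] | C=C[C@@](C)(O)CCC=C(C)C | starting material
9 | (5S)-5-ethenyl-5-methyloxolan-2-ol (lactol; anomers; ring form of (S)-4-hydroxy-4-methylhex-5-enal) | C=C[C@@]1(C)OC(O)CC1 | intermediate
10 | (2R,3aS)-2-[(2S)-5-hydroxy-2-methyloxolan-2-yl]-5,5-dimethyl-7-[(2R)-2-methylbutanoyl]-3a-(3-methylbut-2-en-1-yl)-3,3a-dihydro-1-benzofuran-4,6(2H,5H)-dione (lactol anomers) | CC[C@@H](C)C(=O)C1=C2O[C@@H]([C@@]3(C)OC(O)CC3)C[C@]2(CC=C(C)C)C(=O)C(C)(C)C1=O | intermediate
11 | (2R,3aS)-2-[(2S)-2-hydroxy-6-methylhept-5-en-2-yl]-5,5-dimethyl-7-[(2R)-2-methylbutanoyl]-3a-(3-methylbut-2-en-1-yl)-3,3a-dihydro-1-benzofuran-4,6(2H,5H)-dione (CNP0306408.2) | CC[C@@H](C)C(=O)C1=C2O[C@@H]([C@@](C)(O)CCC=C(C)C)C[C@]2(CC=C(C)C)C(=O)C(C)(C)C1=O | target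

**Step count and risks**
Total steps: 6. Longest linear sequence: 5 (steps 1, 2, 3, 5, 6 from phloroglucinol); the linalool branch is steps 4, 5, 6.

Steps most likely to fail:

1. Step 5 (oxidative [3+2]; slow intermolecular addition of a hindered tertiary radical, over-oxidation of the prenylated carbon, no diastereocontrol). The fallback sets out from 7 and comes back at 10, replacing the one-pot oxidation by a stepwise atom-transfer sequence. Compound 7 is brominated at C6 (NBS, CH2Cl2, 0 °C) to the isolable enolonium equivalent 6-bromo triketone F1. A Kharasch atom-transfer radical addition of F1 across the vinyl group of 9 (Et3B, air, CH2Cl2, rt) gives the secondary bromide adduct F2, in which bromine transfer outruns side reactions of the adduct radical. Silver-assisted 5-exo O-alkylation by the C1 enol oxygen (AgOSO2CF3, 2,6-lutidine, CH2Cl2) then closes the dihydrofuran to 10, with the same diastereomer separation.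

2. Step 6 (Wittig on a polycarbonyl substrate; risk of epimerising the acyl α-centre or attack on ring carbonyls by the basic ylide). The fallback sets out from 8 and comes back at 11, using a mask that is removed reductively instead of by olefination. Bromoetherification of 8 (2,4,4,6-tetrabromocyclohexa-2,5-dien-1-one, MeNO2, 0 °C) ties the chain alkene and the tertiary alcohol into the bromo-oxane F3 (the co-formed oxolane isomer is removed by chromatography). The step-5 annulation of 7 with F3 gives the bromo-oxane bicycle F4 after the same separation. Zinc dust (NH4Cl, EtOH, reflux) then effects a Boord-type reductive β-elimination that regenerates both the trisubstituted alkene and the tertiary alcohol, giving 11 without base.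

3. Step 3 (mono-C-prenylation; competing O- and double alkylation). The fallback sets out from 4 and comes back at 7, reversing the order of alkylation and dearomatisation. Aromatic C-prenylation of 4 with 6 in aqueous KOH at 0 °C gives the monoprenyl acylphloroglucinol F5. Dearomatising gem-dimethylation of F5 at its one unsubstituted ring carbon (MeI, NaOMe, MeOH) then gives 7.

**Further compounds**
F1 | step 5 | 6-bromo-3-hydroxy-4,4-dimethyl-6-(3-methylbut-2-en-1-yl)-2-[(2R)-2-methylbutanoyl]cyclohex-2-ene-1,5-dione (C6 epimers) | CC[C@@H](C)C(=O)C1=C(O)C(C)(C)C(=O)C(Br)(CC=C(C)C)C1=O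
F2 | step 5 | 6-{2-bromo-2-[(2S)-5-hydroxy-2-methyloxolan-2-yl]ethyl}-3-hydroxy-4,4-dimethyl-6-(3-methylbut-2-en-1-yl)-2-[(2R)-2-methylbutanoyl]cyclohex-2-ene-1,5-dione (epimers at C6 and CHBr) | CC[C@@H](C)C(=O)C1=C(O)C(C)(C)C(=O)C(CC=C(C)C)(CC(Br)[C@@]2(C)OC(O)CC2)C1=O
F3 | step 6 | (6S)-3-bromo-6-ethenyl-2,2,6-trimethyloxane (C3 epimers) | C=C[C@]1(C)CCC(Br)C(C)(C)O1
F4 | step 6 | (2R,3aS)-2-[(2S)-5-bromo-2,6,6-trimethyloxan-2-yl]-5,5-dimethyl-7-[(2R)-2-methylbutanoyl]-3a-(3-methylbut-2-en-1-yl)-3,3a-dihydro-1-benzofuran-4,6(2H,5H)-dione (CHBr epimers) | CC[C@@H](C)C(=O)C1=C2O[C@@H]([C@]3(C)CCC(Br)C(C)(C)O3)C[C@]2(CC=C(C)C)C(=O)C(C)(C)C1=O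
F5 | step 3 | (2R)-2-methyl-1-[2,4,6-trihydroxy-3-(3-methylbut-2-en-1-yl)phenyl]butan-1-one | CC[C@@H](C)C(=O)c1c(O)cc(O)c(CC=C(C)C)c1O
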